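**Retrosynthetic overview**
1. Disconnection at the C13–C14 single bond. The left C18 piece is a methyl-capped enyne (C12≡C13–CH3) that already carries ring A as the cross-conjugated triene. The right C22 piece is a "normal" all-E polyenal (C14 aldehyde) whose ring B is still a plain 3'-silyloxy-β ring (C5'=C6', C4'H2).
2. Enabling feature: between C14 and C4' of ring B the target is the retro ("anhydro") form of a normal polyene. An oxygen on C14 and a hydrogen on C4' are linked by six conjugated C=C (C15=C15', C14'=C13', C12'=C11', C10'=C9', C8'=C7', C6'=C5'). On the other side the quaternary C1 of ring A offers no removable proton.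
3. Key step (one flask): hydrozirconation of C12≡C13, Zr-to-Zn exchange, addition to the C14 aldehyde, O-sulfonylation and 1,14-elimination. It makes C13–C14, sets C12=C13, removes the C14 oxygen and shifts six double bonds to give the ring B diene unit (C4'=C5', C6'=C7').
4. Left half from safranal (HWE, DIBAL, propynyl Grignard, vinylogous 1,10-dehydration). Right half from (4R,6R)-actinol (enol triflate, Stille coupling, two HWE/DIBAL homologations). Last step: desilylation.
5. Ring order: no ring is closed. Ring A (from safranal) receives its triene pattern in step 4; ring B (from actinol, carrying C3') receives its retro pattern in step 14.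

Key step: step 14

Remark: carotenoid numbering is used (left half C1–C15 with ring A, right half C1'–C15' with ring B). Safranal, (4R,6R)-actinol and the two phosphonates are taken as catalogue chemicals. The 3'S centre of the target has the spatial arrangement of C4 in (4R)-actinol; the descriptor changes only when C4' becomes sp2. All polyenes are handled under argon in dim light.

Step 1
Reactants: 1 safranal (2,6,6-trimethylcyclohexa-1,3-diene-1-carbaldehyde); 2 diethyl (3-cyano-2-methylallyl)phosphonate (E/Z mixture)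
Product: 3 (2E,4E)-3-methyl-5-(2,6,6-trimethylcyclohexa-1,3-dien-1-yl)penta-2,4-dienenitrile
Conditions: NaH, THF, 0 °C to rt
Reagents that add atoms: diethyl (3-cyano-2-methylallyl)phosphonate, CCOP(=O)(OCC)CC(C)=CC#N
Why: Horner–Wadsworth–Emmons olefination of the hindered dienal with the nitrile-stabilised allylic phosphonate should give the E C7=C8 bond, and the geometry at C9=C10 need not be uniform because that bond becomes a single bond in step 4.

Step 2
Reactants: 3 (2E,4E)-3-methyl-5-(2,6,6-trimethylcyclohexa-1,3-dien-1-yl)penta-2,4-dienenitrile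
Product: 5 (2E,4E)-3-methyl-5-(2,6,6-trimethylcyclohexa-1,3-dien-1-yl)penta-2,4-dienal, via iminoalane 4 (not isolated)
Conditions: DIBAL-H, toluene, −78 °C; then aq. Rochelle salt, rt
Reagents that add atoms: water, O
Why: Partial hydride reduction of the conjugated nitrile stops at the N-aluminio aldimine, which is hydrolysed on work-up to the aldehyde (standard nitrile-to-aldehyde DIBAL reduction).

Step 3
Reactants: 5 (2E,4E)-3-methyl-5-(2,6,6-trimethylcyclohexa-1,3-dien-1-yl)penta-2,4-dienal; 6 1-propynylmagnesium bromide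
Product: 7 (5E,7E)-6-methyl-8-(2,6,6-trimethylcyclohexa-1,3-dien-1-yl)octa-5,7-dien-2-yn-4-ol (racemic)
Conditions: THF, −78 to 0 °C; aq. NH4Cl
Reagents that add atoms: 1-propynylmagnesium bromide, CC#C[Mg]Br
Why: Grignard 1,2-addition of the alkynyl nucleophile to the polyenal installs C12≡C13–CH3, and the new carbinol centre is made racemic on purpose because it is destroyed in step 4.

Step 4
Reactants: 7 (5E,7E)-6-methyl-8-(2,6,6-trimethylcyclohexa-1,3-dien-1-yl)octa-5,7-dien-2-yn-4-ol
Product: 9 6-[(2E,4E)-3-methylocta-2,4-dien-6-yn-1-ylidene]-1,5,5-trimethylcyclohexa-1,3-diene (exocyclic bond Z: C8 syn to C1), via mesylate 8 (not isolated)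
Conditions: Ms2O, iPr2NEt, CH2Cl2, −40 to 0 °C, dark
Reagents that add atoms: none
Why: The allylic and propargylic mesylate should ionise to a cation spread over C11, C9, C7, C5 and C3, and loss of H-2 (a vinylogous 1,10-elimination of the anhydroretinol type, with the same terminal proton that is lost when 3-hydroxy retro-carotenoids are dehydrated) gives the triene ring A; the new C8=C9 and C10=C11 bonds come from s-trans single bonds and should be E, and the exocyclic bond should settle with C8 on the less crowded gem-dimethyl side.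

Step 5
Reactants: 10 (4R,6R)-4-hydroxy-2,2,6-trimethylcyclohexanone (actinol); 11 tert-butyldimethylsilyl chloride
Product: 12 (4R,6R)-4-[(tert-butyldimethylsilyl)oxy]-2,2,6-trimethylcyclohexanone
Conditions: imidazole, DMF, rt
Reagents that add atoms: tert-butyldimethylsilyl chloride, CC(C)(C)[Si](C)(C)Cl
Why: Imidazole-promoted silylation protects the secondary alcohol without touching either stereocentre.

Step 6
Reactants: 12 (4R,6R)-4-[(tert-butyldimethylsilyl)oxy]-2,2,6-trimethylcyclohexanone; 13 N-phenylbis(trifluoromethanesulfonimide)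
Product: 15 (4R)-4-[(tert-butyldimethylsilyl)oxy]-2,6,6-trimethylcyclohex-1-en-1-yl trifluoromethanesulfonate, via lithium enolate 14 (not isolated)
Conditions: LDA, THF, −78 °C; then PhNTf2, −78 to 0 °C
Reagents that add atoms: N-phenylbis(trifluoromethanesulfonimide), O=S(=O)(N(c1ccccc1)S(=O)(=O)C(F)(F)F)C(F)(F)F
Why: C2 is quaternary, so the ketone can enolise only toward C6 and O-triflation of that single enolate gives one enol triflate (enolate triflation); the C6 stereocentre is given up on purpose and C4 is not touched.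

Step 7
Reactants: 16 (E)-3-methylpent-2-en-4-yn-1-ol; 17 tributyltin hydride
Product: 18 (2E,4E)-3-methyl-5-(tributylstannyl)penta-2,4-dien-1-ol
Conditions: PdCl2(PPh3)2 (2 mol %), THF, 0 °C
Reagents that add atoms: tributyltin hydride, CCCC[SnH](CCCC)CCCC
Why: Palladium-catalysed hydrostannation adds Sn–H syn across the terminal alkyne with tin on the terminal carbon, giving the E-alkenylstannane.

Step 8
Reactants: 15 (4R)-4-[(tert-butyldimethylsilyl)oxy]-2,6,6-trimethylcyclohex-1-en-1-yl trifluoromethanesulfonate; 18 (2E,4E)-3-methyl-5-(tributylstannyl)penta-2,4-dien-1-ol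
Product: 19 (2E,4E)-5-[(4R)-4-[(tert-butyldimethylsilyl)oxy]-2,6,6-trimethylcyclohex-1-en-1-yl]-3-methylpenta-2,4-dien-1-ol
Conditions: Pd2(dba)3, AsPh3, NMP, 60 °C
Reagents that add atoms: none
Why: Stille coupling of the hindered tetrasubstituted enol triflate with the dienylstannane, under ligand conditions chosen for slow transmetalation, forms the C6'–C7' bond with retention of the stannane geometry.

Step 9
Reactants: 19 (2E,4E)-5-[(4R)-4-[(tert-butyldimethylsilyl)oxy]-2,6,6-trimethylcyclohex-1-en-1-yl]-3-methylpenta-2,4-dien-1-ol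
Product: 20 (2E,4E)-5-[(4R)-4-[(tert-butyldimethylsilyl)oxy]-2,6,6-trimethylcyclohex-1-en-1-yl]-3-methylpenta-2,4-dienal
Conditions: MnO2, CH2Cl2, rt
Reagents that add atoms: none
Why: MnO2 oxidises only the primary allylic alcohol and leaves the silyl ether and the triene untouched (allylic alcohol oxidation).

Step 10
Reactants: 20 (2E,4E)-5-[(4R)-4-[(tert-butyldimethylsilyl)oxy]-2,6,6-trimethylcyclohex-1-en-1-yl]-3-methylpenta-2,4-dienal; 2 diethyl (3-cyano-2-methylallyl)phosphonate
Product: 21 (2E,4E,6E,8E)-9-[(4R)-4-[(tert-butyldimethylsilyl)oxy]-2,6,6-trimethylcyclohex-1-en-1-yl]-3,7-dimethylnona-2,4,6,8-tetraenenitrile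
Conditions: NaH, THF, 0 °C to rt
Reagents that add atoms: diethyl (3-cyano-2-methylallyl)phosphonate, CCOP(=O)(OCC)CC(C)=CC#N
Why: Horner–Wadsworth–Emmons olefination adds C12'–C15' with an E C11'=C12' bond, as in the usual C15 + C5 retinoid homologation.

Step 11
Reactants: 21 (2E,4E,6E,8E)-9-[(4R)-4-[(tert-butyldimethylsilyl)oxy]-2,6,6-trimethylcyclohex-1-en-1-yl]-3,7-dimethylnona-2,4,6,8-tetraenenitrile
Product: 23 (2E,4E,6E,8E)-9-[(4R)-4-[(tert-butyldimethylsilyl)oxy]-2,6,6-trimethylcyclohex-1-en-1-yl]-3,7-dimethylnona-2,4,6,8-tetraenal, via iminoalane 22 (not isolated)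
Conditions: DIBAL-H, toluene, −78 °C; then aq. Rochelle salt, rt
Reagents that add atoms: water, O
Why: DIBAL reduction of the nitrile to the aldimine and hydrolysis gives the silyl-protected (3R)-3-hydroxyretinal, and the silyl ether is inert to DIBAL at low temperature.

Step 12
Reactants: 23 (2E,4E,6E,8E)-9-[(4R)-4-[(tert-butyldimethylsilyl)oxy]-2,6,6-trimethylcyclohex-1-en-1-yl]-3,7-dimethylnona-2,4,6,8-tetraenal; 24 diethyl cyanomethylphosphonate
Product: 25 (2E,4E,6E,8E,10E)-11-[(4R)-4-[(tert-butyldimethylsilyl)oxy]-2,6,6-trimethylcyclohex-1-en-1-yl]-5,9-dimethylundeca-2,4,6,8,10-pentaenenitrile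
Conditions: NaH, THF, 0 °C to rt
Reagents that add atoms: diethyl cyanomethylphosphonate, CCOP(=O)(CC#N)OCC
Why: Horner–Wadsworth–Emmons C2 extension adds C15 and C14, and the geometry of the new C15'=C15 bond is not critical because this bond becomes a single bond in step 14.

Step 13
Reactants: 25 (2E,4E,6E,8E,10E)-11-[(4R)-4-[(tert-butyldimethylsilyl)oxy]-2,6,6-trimethylcyclohex-1-en-1-yl]-5,9-dimethylundeca-2,4,6,8,10-pentaenenitrile
Product: 27 (2E,4E,6E,8E,10E)-11-[(4R)-4-[(tert-butyldimethylsilyl)oxy]-2,6,6-trimethylcyclohex-1-en-1-yl]-5,9-dimethylundeca-2,4,6,8,10-pentaenal, via iminoalane 26 (not isolated)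
Conditions: DIBAL-H, toluene, −78 °C; then aq. Rochelle salt, rt
Reagents that add atoms: water, O
Why: The same nitrile-to-aldehyde DIBAL reduction delivers the C22 aldehyde with C14 at the aldehyde oxidation level.

Step 14
Reactants: 9 6-[(2E,4E)-3-methylocta-2,4-dien-6-yn-1-ylidene]-1,5,5-trimethylcyclohexa-1,3-diene; 27 (2E,4E,6E,8E,10E)-11-[(4R)-4-[(tert-butyldimethylsilyl)oxy]-2,6,6-trimethylcyclohex-1-en-1-yl]-5,9-dimethylundeca-2,4,6,8,10-pentaenal
Product: 32 3'-O-tert-butyldimethylsilyl ether of the target, via alkenylzirconocene chloride 28 (not isolated), via alkenylmethylzinc 29 (not isolated), via methylzinc alkoxide 30 (not isolated), via C14 mesylate 31 (not isolated)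
Conditions: Cp2Zr(H)Cl, CH2Cl2, rt; Me2Zn, toluene, −65 °C; then 27, 0 °C; then iPr2NEt, Ms2O, −40 to 0 °C; one flask, dark
Reagents that add atoms: none
Why: Syn-hydrozirconation of the methyl-capped enyne puts zirconium on the less hindered C13 and fixes C12=C13 as E, and after Zr-to-Zn exchange the alkenylzinc adds 1,2 to the aldehyde to make the C13–C14 bond (hydrozirconation–transmetalation–carbonyl addition, a known sequence for internal alkynes and enals). The bis-polyenylic C14 alkoxide is sulfonylated in the same flask and ionises at once to a cation delocalised from C2 through C14 to C5', and amine-assisted loss of H-4' completes a vinylogous 1,14-elimination that moves the six double bonds C15=C15' to C6'=C5' into the retro positions; the closest known reaction is the dehydration of retinol to anhydroretinol, the same event over five double bonds. No ring is closed and no stereocentre is created: C14 is stereogenic only in passing, and C3', one carbon away from the deprotonation site, keeps the configuration brought in from 10 (its descriptor becomes S only because C4' turns sp2). The selectivity needed is proton loss from C4' and not from a chain methyl or by capture of the cation: ring A cannot give up a proton because C1 is quaternary, base and counter-ion are non-nucleophilic, and only loss of H-4' gives the fully linear conjugation. The new double bonds arise from s-trans single bonds of the aldehyde and should form E, the former double bonds of 27 become freely rotating single bonds so their geometry is erased, and the exocyclic C6'=C7' bond is expected to settle with C8' on the side of C1', the less strained arrangement to which retro end groups equilibrate thermally.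

Step 15
Reactants: 32 3'-O-tert-butyldimethylsilyl ether of the target
Product: 33 target CNP0202479.1
Conditions: Bu4NF, AcOH, THF, 0 °C to rt, dark
Reagents that add atoms: none
Why: Fluoride-induced Si–O cleavage under buffered, non-acidic conditions frees the allylic 3'-alcohol without ionising it and without touching the C3' stereocentre or the polyene (desilylation).

**Compound list**
1 | safranal (2,6,6-trimethylcyclohexa-1,3-diene-1-carbaldehyde) | O=CC1=C(C)C=CCC1(C)C | starting material
2 | diethyl (3-cyano-2-methylallyl)phosphonate (E/Z mixture) | CCOP(=O)(OCC)CC(C)=CC#N | starting material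
3 | (2E,4E)-3-methyl-5-(2,6,6-trimethylcyclohexa-1,3-dien-1-yl)penta-2,4-dienenitrile | N#C/C=C(C)/C=C/C1=C(C)C=CCC1(C)C | intermediate
4 | N-(diisobutylalumanyl) aldimine from 3 (not isolated) | CC(C)C[Al](CC(C)C)N=C/C=C(C)/C=C/C1=C(C)C=CCC1(C)C | intermediate
5 | (2E,4E)-3-methyl-5-(2,6,6-trimethylcyclohexa-1,3-dien-1-yl)penta-2,4-dienal | O=C/C=C(C)/C=C/C1=C(C)C=CCC1(C)C | intermediate
6 | 1-propynylmagnesium bromide | CC#C[Mg]Br | starting material
7 | (5E,7E)-6-methyl-8-(2,6,6-trimethylcyclohexa-1,3-dien-1-yl)octa-5,7-dien-2-yn-4-ol (racemic) | CC#CC(O)/C=C(C)/C=C/C1=C(C)C=CCC1(C)C | intermediate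
8 | methanesulfonate of 7 (not isolated) | CC#CC(OS(C)(=O)=O)/C=C(C)/C=C/C1=C(C)C=CCC1(C)C | intermediate
9 | 6-[(2E,4E)-3-methylocta-2,4-dien-6-yn-1-ylidene]-1,5,5-trimethylcyclohexa-1,3-diene, exocyclic bond Z (C8 syn to C1) | CC#C/C=C/C(C)=C/C=C1/C(C)=CC=CC1(C)C | intermediate
10 | (4R,6R)-4-hydroxy-2,2,6-trimethylcyclohexanone (actinol) | O=C1[C@H](C)C[C@@H](O)CC1(C)C | starting material
11 | tert-butyldimethylsilyl chloride | CC(C)(C)[Si](C)(C)Cl | starting material
12 | (4R,6R)-4-[(tert-butyldimethylsilyl)oxy]-2,2,6-trimethylcyclohexanone | O=C1[C@H](C)C[C@@H](O[Si](C)(C)C(C)(C)C)CC1(C)C | intermediate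
13 | N-phenylbis(trifluoromethanesulfonimide) | O=S(=O)(N(c1ccccc1)S(=O)(=O)C(F)(F)F)C(F)(F)F | starting material
14 | lithium enolate of 12 (not isolated) | [Li]OC1=C(C)C[C@@H](O[Si](C)(C)C(C)(C)C)CC1(C)C | intermediate
15 | (4R)-4-[(tert-butyldimethylsilyl)oxy]-2,6,6-trimethylcyclohex-1-en-1-yl trifluoromethanesulfonate | FC(F)(F)S(=O)(=O)OC1=C(C)C[C@@H](O[Si](C)(C)C(C)(C)C)CC1(C)C | intermediate
16 | (E)-3-methylpent-2-en-4-yn-1-ol | C#C/C(C)=C/CO | starting material
17 | tributyltin hydride | CCCC[SnH](CCCC)CCCC | starting material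
18 | (2E,4E)-3-methyl-5-(tributylstannyl)penta-2,4-dien-1-ol | CCCC[Sn](CCCC)(CCCC)/C=C/C(C)=C/CO | intermediate
19 | (2E,4E)-5-[(4R)-4-[(tert-butyldimethylsilyl)oxy]-2,6,6-trimethylcyclohex-1-en-1-yl]-3-methylpenta-2,4-dien-1-ol | OC/C=C(C)/C=C/C1=C(C)C[C@@H](O[Si](C)(C)C(C)(C)C)CC1(C)C | intermediate
20 | (2E,4E)-5-[(4R)-4-[(tert-butyldimethylsilyl)oxy]-2,6,6-trimethylcyclohex-1-en-1-yl]-3-methylpenta-2,4-dienal | O=C/C=C(C)/C=C/C1=C(C)C[C@@H](O[Si](C)(C)C(C)(C)C)CC1(C)C | intermediate
21 | (2E,4E,6E,8E)-9-[(4R)-4-[(tert-butyldimethylsilyl)oxy]-2,6,6-trimethylcyclohex-1-en-1-yl]-3,7-dimethylnona-2,4,6,8-tetraenenitrile | N#C/C=C(C)/C=C/C=C(C)/C=C/C1=C(C)C[C@@H](O[Si](C)(C)C(C)(C)C)CC1(C)C | intermediate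
22 | N-(diisobutylalumanyl) aldimine from 21 (not isolated) | CC(C)C[Al](CC(C)C)N=C/C=C(C)/C=C/C=C(C)/C=C/C1=C(C)C[C@@H](O[Si](C)(C)C(C)(C)C)CC1(C)C | intermediate
23 | (2E,4E,6E,8E)-9-[(4R)-4-[(tert-butyldimethylsilyl)oxy]-2,6,6-trimethylcyclohex-1-en-1-yl]-3,7-dimethylnona-2,4,6,8-tetraenal | O=C/C=C(C)/C=C/C=C(C)/C=C/C1=C(C)C[C@@H](O[Si](C)(C)C(C)(C)C)CC1(C)C | intermediate
24 | diethyl cyanomethylphosphonate | CCOP(=O)(CC#N)OCC | starting material
25 | (2E,4E,6E,8E,10E)-11-[(4R)-4-[(tert-butyldimethylsilyl)oxy]-2,6,6-trimethylcyclohex-1-en-1-yl]-5,9-dimethylundeca-2,4,6,8,10-pentaenenitrile | N#C/C=C/C=C(C)/C=C/C=C(C)/C=C/C1=C(C)C[C@@H](O[Si](C)(C)C(C)(C)C)CC1(C)C | intermediate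
26 | N-(diisobutylalumanyl) aldimine from 25 (not isolated) | CC(C)C[Al](CC(C)C)N=C/C=C/C=C(C)/C=C/C=C(C)/C=C/C1=C(C)C[C@@H](O[Si](C)(C)C(C)(C)C)CC1(C)C | intermediate
27 | (2E,4E,6E,8E,10E)-11-[(4R)-4-[(tert-butyldimethylsilyl)oxy]-2,6,6-trimethylcyclohex-1-en-1-yl]-5,9-dimethylundeca-2,4,6,8,10-pentaenal | O=C/C=C/C=C(C)/C=C/C=C(C)/C=C/C1=C(C)C[C@@H](O[Si](C)(C)C(C)(C)C)CC1(C)C | intermediate
28 | C13 alkenylzirconocene chloride from 9 (Zr on C13, C11 trans to Zr; not isolated) | C/C(=C\C=C\C(C)=C\C=C1\C(C)=CC=CC1(C)C)[Zr](Cl)(C1C=CC=C1)C1C=CC=C1 | intermediate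
29 | C13 alkenyl(methyl)zinc (not isolated) | C/C(=C\C=C\C(C)=C\C=C1\C(C)=CC=CC1(C)C)[Zn]C | intermediate
30 | methylzinc alkoxide of the C14 carbinol (C13–C14 bond formed, both configurations at C14; not isolated) | C[Zn]OC(/C(C)=C/C=C/C(C)=C/C=C1/C(C)=CC=CC1(C)C)/C=C/C=C(C)/C=C/C=C(C)/C=C/C1=C(C)C[C@@H](O[Si](C)(C)C(C)(C)C)CC1(C)C | intermediate
31 | C14 methanesulfonate of that carbinol (not isolated) | CS(=O)(=O)OC(/C(C)=C/C=C/C(C)=C/C=C1/C(C)=CC=CC1(C)C)/C=C/C=C(C)/C=C/C=C(C)/C=C/C1=C(C)C[C@@H](O[Si](C)(C)C(C)(C)C)CC1(C)C | intermediate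
32 | 3'-O-tert-butyldimethylsilyl ether of the target (all-E chain, C8 syn to C1, C8' syn to C1', 3'S) | CC1=CC=CC(C)(C)\C1=C/C=C(C)/C=C/C=C(C)/C=C/C=C/C(C)=C/C=C/C(C)=C/C=C1/C(C)=C[C@@H](O[Si](C)(C)C(C)(C)C)CC1(C)C | intermediate
33 | target CNP0202479.1: ring A 2,6,6-trimethylcyclohexa-2,4-dien-1-ylidene and ring B (4S)-4-hydroxy-2,6,6-trimethylcyclohex-2-en-1-ylidene joined by the all-E 3,7,12,16-tetramethyloctadeca-2,4,6,8,10,12,14,16-octaene-1,18-diylidene chain (C8 syn to C1, C8' syn to C1') | CC1=CC=CC(C)(C)\C1=C/C=C(C)/C=C/C=C(C)/C=C/C=C/C(C)=C/C=C/C(C)=C/C=C1/C(C)=C[C@@H](O)CC1(C)C | target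

**Step count and risks**
Total steps: 15. Longest linear sequence: 10 (steps 5, 6, 8, 9, 10, 11, 12, 13, 14, 15).

Most likely to fail, first: step 14. Zirconium may add to C12 instead of C13. After ionisation the cation may lose a proton from a chain methyl, be captured by a nucleophile, suffer migration of a C1 methyl in ring A (aromatisation), or the allylic C3' silyl ether of the product may ionise again. Fallback (sets out from 23 and 9, returns at 32): the union is changed to a cross-coupling of two preformed retro halves. Ethynylmagnesium bromide adds to aldehyde 23 to give the propargylic carbinol F1. Ms2O/iPr2NEt then performs the vinylogous dehydration on this smaller substrate, which contains no ring A and is the direct anhydroretinol case (1,12-elimination, loss of H-4'), giving the right-hand retro enyne F2 with a terminal alkyne. Enyne 9 is hydrozirconated and iodinated (Cp2Zr(H)Cl, then I2) to the alkenyl iodide F3, from which a regioisomer can be separated. Hydrozirconation of the terminal alkyne of F2 (Zr on C14), exchange with ZnCl2 and Negishi coupling with F3 under Pd(PPh3)4 forms the C13–C14 bond with retention at both sp2 carbons and gives 32.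

Second: step 4. Proton loss may occur from the C9 methyl, or the cation may be captured at C3, instead of clean loss of H-2. Fallback (sets out from 7, returns at 9): the one-step vinylogous elimination is replaced by allylic transposition followed by base-induced dehydrohalogenation. PBr3 in Et2O at −30 °C converts 7 into the allylic bromide, which should equilibrate by bromide return to the through-conjugated 3-bromo retro enyne F4. DBU in THF then removes HBr across C2–C3 (the only β-hydrogens are on C2) to give 9.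

Third: step 8. Oxidative addition and transmetalation at the tetrasubstituted enol triflate may be too slow, with triflate hydrolysis or stannane homocoupling taking over. Fallback (sets out from 12 and 16, returns at 20): the C6'–C7' bond is made by carbonyl addition instead of cross-coupling. The dianion of 16 (2 equiv n-BuLi) adds to the ketone of 12 to give the yne-diol F5. Red-Al reduces the propargylic triple bond to the E alkene under direction of the tertiary alkoxide, giving the ene-diol F6. MnO2 oxidises only the primary allylic alcohol to the hydroxy aldehyde F7. POCl3/pyridine dehydrates the tertiary alcohol toward C5', the only ring position with a β-hydrogen, to give aldehyde 20.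

Further compounds
F1 | step 14 | (4E,6E,8E,10E)-11-[(4R)-4-[(tert-butyldimethylsilyl)oxy]-2,6,6-trimethylcyclohex-1-en-1-yl]-5,9-dimethylundeca-4,6,8,10-tetraen-1-yn-3-ol | C#CC(O)/C=C(C)/C=C/C=C(C)/C=C/C1=C(C)C[C@@H](O[Si](C)(C)C(C)(C)C)CC1(C)C
F2 | step 14 | right-hand retro enyne: (4S)-silyloxy ring B ylidene carrying the all-E 3,7-dimethylundeca-2,4,6,8-tetraen-10-yn-1-ylidene chain | C#C/C=C/C(C)=C/C=C/C(C)=C/C=C1/C(C)=C[C@@H](O[Si](C)(C)C(C)(C)C)CC1(C)C
F3 | step 14 | C13 alkenyl iodide from 9 (iodine on C13, C11 trans to iodine) | C/C(I)=C\C=C\C(C)=C\C=C1\C(C)=CC=CC1(C)C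
F4 | step 4 | 3-bromo-6-[(2E,4E)-3-methylocta-2,4-dien-6-yn-1-ylidene]-1,5,5-trimethylcyclohex-1-ene (racemic) | CC#C/C=C/C(C)=C/C=C1/C(C)=CC(Br)CC1(C)C
F5 | step 8 | yne-diol from 12 and 16 (tertiary alcohol at C6', both configurations) | OC/C=C(C)/C#CC1(O)[C@H](C)C[C@@H](O[Si](C)(C)C(C)(C)C)CC1(C)C
F6 | step 8 | (2E,4E)-ene-diol from F5 | OC/C=C(C)/C=C/C1(O)[C@H](C)C[C@@H](O[Si](C)(C)C(C)(C)C)CC1(C)C
F7 | step 8 | (2E,4E)-hydroxy aldehyde from F6 | O=C/C=C(C)/C=C/C1(O)[C@H](C)C[C@@H](O[Si](C)(C)C(C)(C)C)CC1(C)C
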